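Ring B, the central benzene that carries the free C1 hydroxyl, the neighbouring C2 aryl ether oxygen and the ethylene bridge at C4 (para to OH), is built from acyclic pieces instead of being coupled. Its O–C2–C1–O unit is the OCH2C(=O) of an aryloxyacetone, so the diaryl ether oxygen comes from a Williamson alkylation. One Michael/aldol condensation of this ketone with an α-substituted acrolein that carries the ring A arm forms C2–C3 and C5–C6 and closes the carbocycle; dehydrogenation then reveals the phenol. The precursors are aryloxyacetone 7, with rings C and D already joined and the ring D phenol as benzyl ether, and 2-methylene aldehyde 11.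

Key step: step 6

Remark: the target has no stereogenic element, so "single enantiomer" is taken to mean the one achiral compound; the sp3 centres made in step 6 are erased in step 7.

Ring labels: A = 3-methoxyphenyl; B = central phenol ring (C1 OH, C2 OAr, C4 bridge); C = 1,4-phenylene; D = 3-hydroxyphenyl.

**Route**

Step 1
Reactants: 1 4-vinylphenyl acetate (4-acetoxystyrene); 2 1-(benzyloxy)-3-bromobenzene
Product: 5 4-{2-[3-(benzyloxy)phenyl]ethyl}phenol, via acetoxyaryl alkylborane 3 (not isolated), via hydroxyaryl alkylborane 4 (not isolated)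
Conditions: 9-BBN, THF, 0 °C to rt; 3 M aq NaOH, rt; then 2, Pd(dppf)Cl2 (3 mol%), 65 °C; 1 M HCl work-up
Reagents that add atoms: none
Why: Anti-Markovnikov hydroboration of the styrene with 9-BBN gives the primary alkylborane, hydroxide cleaves the aryl acetate and forms the borate, and a B-alkyl Suzuki–Miyaura coupling with the aryl bromide then joins rings C and D as a saturated bridge without any alkene hydrogenation that could endanger the benzyl ether.

Step 2
Reactants: 5 4-{2-[3-(benzyloxy)phenyl]ethyl}phenol; 6 chloroacetone
Product: 7 1-(4-{2-[3-(benzyloxy)phenyl]ethyl}phenoxy)propan-2-one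
Conditions: K2CO3, acetone, reflux
Reagents that add atoms: none
Why: Williamson ether synthesis, in which the phenoxide displaces chloride from the highly SN2-reactive α-chloro ketone and so sets the future diaryl ether oxygen without an aryl–oxygen coupling.

Step 3
Reactants: 8 4-(3-methoxyphenyl)butanoic acid
Product: 9 4-(3-methoxyphenyl)butan-1-ol
Conditions: BH3·THF, THF, 0 °C to rt; aqueous work-up
Reagents that add atoms: none
Why: Borane reduces the carboxylic acid chemoselectively through the acyloxyborane to the primary alcohol and leaves the anisole untouched.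

Step 4
Reactants: 9 4-(3-methoxyphenyl)butan-1-ol
Product: 10 4-(3-methoxyphenyl)butanal
Conditions: TEMPO (10 mol%), PhI(OAc)2, CH2Cl2, rt
Reagents that add atoms: none
Why: Oxoammonium-mediated oxidation (TEMPO/PhI(OAc)2) of a primary alcohol stops cleanly at the aldehyde under anhydrous conditions.

Step 5
Reactants: 10 4-(3-methoxyphenyl)butanal
Product: 11 4-(3-methoxyphenyl)-2-methylenebutanal
Conditions: 37% aq CH2O, pyrrolidine (10 mol%), EtCO2H (10 mol%), i-PrOH, 45 °C
Reagents that add atoms: formaldehyde, C=O
Why: Amine-catalysed Mannich-type α-methylenation, in which the aldehyde enamine adds to the formaldehyde iminium ion and β-elimination of the amine gives the 2-substituted acrolein, which has no α-hydrogen left and cannot condense again.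

Step 6
Reactants: 7 1-(4-{2-[3-(benzyloxy)phenyl]ethyl}phenoxy)propan-2-one; 11 4-(3-methoxyphenyl)-2-methylenebutanal
Product: 14 6-(4-{2-[3-(benzyloxy)phenyl]ethyl}phenoxy)-4-[2-(3-methoxyphenyl)ethyl]cyclohex-2-en-1-one (racemic mixture of diastereomers), via keto aldehyde 12 (not isolated), via aldol 13 (not isolated)
Conditions: pyrrolidine (0.3 equiv), AcOH (0.3 equiv), PhMe, rt, slow addition of 11 (1.2 equiv); then 80 °C
Reagents that add atoms: none
Why: The amine should convert 7 into the oxygen-bearing enamine (the regiochemistry typical of α-oxygenated acetones), which adds in conjugate fashion to the unsubstituted CH2 terminus of 11 to form the C2–C3 bond of ring B and, after hydrolysis, keto aldehyde 12. The methyl side of the ketone then attacks the aldehyde carbon in a 6-(enolendo)-exo-trig aldol closure to 13 (C5–C6 bond of ring B), and loss of water gives the conjugated enone 14. The closest known reaction type is the Robinson annulation of ketones with α-substituted acroleins, and the ring-closing half is the 1,5-keto aldehyde cyclisation that gives 4-substituted cyclohex-2-enones from aldehyde–methyl vinyl ketone adducts. The two sp3 centres of 14 (the aryloxy-bearing carbon and the side-chain-bearing carbon) and the carbinol centre of 13 form without control, and none is needed because all become sp2 in step 7. The selectivity required is 1,4- over 1,2-addition and single over double Michael addition, which the soft enamine nucleophile, the unhindered methylene terminus and the slow addition of 11 should secure. Regioselectivity of enolisation is not critical, since addition through the methyl group and aldol closure through the aryloxymethylene would give the isomeric 2-aryloxy-4-substituted cyclohex-2-enone, which step 7 converts into the same phenol 16.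

Step 7
Reactants: 14 6-(4-{2-[3-(benzyloxy)phenyl]ethyl}phenoxy)-4-[2-(3-methoxyphenyl)ethyl]cyclohex-2-en-1-one
Product: 16 2-(4-{2-[3-(benzyloxy)phenyl]ethyl}phenoxy)-4-[2-(3-methoxyphenyl)ethyl]phenol, via cyclohexadienone 15 (not isolated)
Conditions: Pd(TFA)2 (5 mol%), 2-(dimethylamino)pyridine (10 mol%), TsOH·H2O (20 mol%), O2 (1 atm), DMSO, 80 °C
Reagents that add atoms: none
Why: Aerobic Pd(II)-catalysed dehydrogenation, in which a palladium enolate at the aryloxy-bearing α′-carbon undergoes β-hydride elimination to the cross-conjugated dienone 15 that tautomerises at once to the phenol, while the ethers and the benzylic CH2 groups, which lack a carbonyl to direct palladation, should remain intact.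

Step 8
Reactants: 16 2-(4-{2-[3-(benzyloxy)phenyl]ethyl}phenoxy)-4-[2-(3-methoxyphenyl)ethyl]phenol
Product: 17 2-{4-[2-(3-hydroxyphenyl)ethyl]phenoxy}-4-[2-(3-methoxyphenyl)ethyl]phenol (target)
Conditions: H2 (1 atm), 10% Pd/C, EtOAc/EtOH, rt
Reagents that add atoms: none
Why: Catalytic hydrogenolysis cleaves the benzylic C–O bond of the aryl benzyl ether, whereas the methyl ether, the diaryl ether and the saturated bridges are inert under these mild conditions.

**Compound list**

1 | 4-vinylphenyl acetate (4-acetoxystyrene) | CC(=O)Oc1ccc(C=C)cc1 | starting material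
2 | 1-(benzyloxy)-3-bromobenzene | Brc1cccc(OCc2ccccc2)c1 | starting material
3 | 9-[2-(4-acetoxyphenyl)ethyl]-9-borabicyclo[3.3.1]nonane | CC(=O)Oc1ccc(CCB2C3CCCC2CCC3)cc1 | intermediate (not isolated)
4 | 9-[2-(4-hydroxyphenyl)ethyl]-9-borabicyclo[3.3.1]nonane (present as sodium phenoxide/hydroxyborate, drawn neutral) | Oc1ccc(CCB2C3CCCC2CCC3)cc1 | intermediate (not isolated)
5 | 4-{2-[3-(benzyloxy)phenyl]ethyl}phenol | Oc1ccc(CCc2cccc(OCc3ccccc3)c2)cc1 | intermediate
6 | chloroacetone | CC(=O)CCl | starting material
7 | 1-(4-{2-[3-(benzyloxy)phenyl]ethyl}phenoxy)propan-2-one | CC(=O)COc1ccc(CCc2cccc(OCc3ccccc3)c2)cc1 | intermediate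
8 | 4-(3-methoxyphenyl)butanoic acid | COc1cccc(CCCC(=O)O)c1 | starting material
9 | 4-(3-methoxyphenyl)butan-1-ol | COc1cccc(CCCCO)c1 | intermediate
10 | 4-(3-methoxyphenyl)butanal | COc1cccc(CCCC=O)c1 | intermediate
11 | 4-(3-methoxyphenyl)-2-methylenebutanal | COc1cccc(CCC(=C)C=O)c1 | intermediate
12 | 4-(4-{2-[3-(benzyloxy)phenyl]ethyl}phenoxy)-2-[2-(3-methoxyphenyl)ethyl]-5-oxohexanal (mixture of stereoisomers) | COc1cccc(CCC(C=O)CC(Oc2ccc(CCc3cccc(OCc4ccccc4)c3)cc2)C(C)=O)c1 | intermediate (not isolated)
13 | 2-(4-{2-[3-(benzyloxy)phenyl]ethyl}phenoxy)-5-hydroxy-4-[2-(3-methoxyphenyl)ethyl]cyclohexan-1-one (mixture of stereoisomers) | COc1cccc(CCC2CC(Oc3ccc(CCc4cccc(OCc5ccccc5)c4)cc3)C(=O)CC2O)c1 | intermediate (not isolated)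
14 | 6-(4-{2-[3-(benzyloxy)phenyl]ethyl}phenoxy)-4-[2-(3-methoxyphenyl)ethyl]cyclohex-2-en-1-one (racemic, mixture of diastereomers) | COc1cccc(CCC2CC(Oc3ccc(CCc4cccc(OCc5ccccc5)c4)cc3)C(=O)C=C2)c1 | intermediate
15 | 2-(4-{2-[3-(benzyloxy)phenyl]ethyl}phenoxy)-4-[2-(3-methoxyphenyl)ethyl]cyclohexa-2,5-dien-1-one (racemic) | COc1cccc(CCC2C=CC(=O)C(Oc3ccc(CCc4cccc(OCc5ccccc5)c4)cc3)=C2)c1 | intermediate (not isolated)
16 | 2-(4-{2-[3-(benzyloxy)phenyl]ethyl}phenoxy)-4-[2-(3-methoxyphenyl)ethyl]phenol | COc1cccc(CCc2ccc(O)c(Oc3ccc(CCc4cccc(OCc5ccccc5)c4)cc3)c2)c1 | intermediate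
17 | 2-{4-[2-(3-hydroxyphenyl)ethyl]phenoxy}-4-[2-(3-methoxyphenyl)ethyl]phenol (CNP0225725.0, achiral) | COc1cccc(CCc2ccc(O)c(Oc3ccc(CCc4cccc(O)c4)cc3)c2)c1 | target

**Step count**

Total steps: 8. Longest linear sequence: 6 steps (steps 3, 4, 5, 6, 7, 8, from acid 8). The other branch (steps 1, 2) joins at step 6.

**Steps most likely to fail**

1. Step 6. The enal may be consumed by oligomerisation faster than by conjugate addition. The first adduct may add a second enal molecule. Ring closure and dehydration may stall at the keto aldehyde stage. The fallback gives up the de novo construction of ring B and makes the diaryl ether by aryl–oxygen coupling, setting out from phenol 5. Copper-catalysed Ullmann-type etherification of 5 with commercial 4-(benzyloxy)-3-bromobenzaldehyde (CuI, N,N-dimethylglycine, Cs2CO3, dioxane, 100 °C) should give 4-(benzyloxy)-3-(4-{2-[3-(benzyloxy)phenyl]ethyl}phenoxy)benzaldehyde F1. Wittig olefination with the ylide from commercial (3-methoxybenzyl)triphenylphosphonium chloride (KOt-Bu, THF, 0 °C to rt) should give 1-(benzyloxy)-2-(4-{2-[3-(benzyloxy)phenyl]ethyl}phenoxy)-4-[2-(3-methoxyphenyl)ethenyl]benzene F2 as an E/Z mixture. Hydrogenation over Pd/C then saturates the alkene and removes both benzyl groups in one operation, so the fallback comes back to the route at target 17.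

2. Step 7. The dehydrogenation may stop short through catalyst deactivation to palladium black. The enone may disproportionate to saturated ketone and phenol. Benzylic positions may be oxidised on prolonged heating under oxygen. The fallback replaces catalytic dehydrogenation by selenoxide elimination and sets out from 14. Kinetic deprotonation at the aryloxy-bearing α′-carbon (LDA, THF, −78 °C) and trapping with PhSeCl should give 6-(4-{2-[3-(benzyloxy)phenyl]ethyl}phenoxy)-4-[2-(3-methoxyphenyl)ethyl]-6-(phenylselanyl)cyclohex-2-en-1-one F3. Oxidation with aqueous H2O2 (CH2Cl2, pyridine, 0 °C) should give the corresponding selenoxide, 6-(4-{2-[3-(benzyloxy)phenyl]ethyl}phenoxy)-4-[2-(3-methoxyphenyl)ethyl]-6-(phenylseleninyl)cyclohex-2-en-1-one F4. Syn-elimination of F4 toward the ring CH2 forms dienone 15, which tautomerises, and the fallback comes back to the route at 16.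

3. Step 5. The 2-methylene aldehyde may dimerise by hetero-Diels–Alder reaction or polymerise during concentration and storage. Its double bond may also migrate into the chain, and the quality of this partner decides step 6. The fallback avoids isolating the free enal and sets out from aldehyde 10. Mannich reaction with dimethylmethylideneammonium iodide (Eschenmoser's salt, CH2Cl2, rt, no added base) should give 2-[(dimethylamino)methyl]-4-(3-methoxyphenyl)butanal F5, kept as its hydroiodide. This salt is charged into step 6 with one equivalent of NaOAc in place of 11. In the warm amine/acid medium it should lose dimethylamine slowly and release the enal at low stationary concentration, so the fallback comes back to the route at 11, formed and consumed in the flask.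

**Further compounds**

F1 | step 6 | 4-(benzyloxy)-3-(4-{2-[3-(benzyloxy)phenyl]ethyl}phenoxy)benzaldehyde | O=Cc1ccc(OCc2ccccc2)c(Oc2ccc(CCc3cccc(OCc4ccccc4)c3)cc2)c1
F2 | step 6 | 1-(benzyloxy)-2-(4-{2-[3-(benzyloxy)phenyl]ethyl}phenoxy)-4-[2-(3-methoxyphenyl)ethenyl]benzene (E/Z mixture) | COc1cccc(C=Cc2ccc(OCc3ccccc3)c(Oc3ccc(CCc4cccc(OCc5ccccc5)c4)cc3)c2)c1
F3 | step 7 | 6-(4-{2-[3-(benzyloxy)phenyl]ethyl}phenoxy)-4-[2-(3-methoxyphenyl)ethyl]-6-(phenylselanyl)cyclohex-2-en-1-one (mixture of stereoisomers) | COc1cccc(CCC2CC(Oc3ccc(CCc4cccc(OCc5ccccc5)c4)cc3)([Se]c3ccccc3)C(=O)C=C2)c1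
F4 | step 7 | 6-(4-{2-[3-(benzyloxy)phenyl]ethyl}phenoxy)-4-[2-(3-methoxyphenyl)ethyl]-6-(phenylseleninyl)cyclohex-2-en-1-one (mixture of stereoisomers) | COc1cccc(CCC2CC(Oc3ccc(CCc4cccc(OCc5ccccc5)c4)cc3)([Se](=O)c3ccccc3)C(=O)C=C2)c1
F5 | step 5 | 2-[(dimethylamino)methyl]-4-(3-methoxyphenyl)butanal (racemic, handled as hydroiodide) | COc1cccc(CCC(CN(C)C)C=O)c1
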